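Whatever happens in a closed flask, the X charged is at every moment X left, Q, or something unread, so I follow the fraction left.

| setting | east | north-east | south-east | west |
|---|---|---|---|---|
| X | 250 mM | 750 mM | 250 mM | 250 mM |
| Q |  |  | 120 mM |  |
| time |  |  |  | 63 min |

| run | time / min | [Q] / mM |
|---|---|---|
| east run | 0.84 | 5 |
| east run | 1.4 | 3 |
| east run | 2.5 | 10 |
| east run | 4.2 | 14 |
| east run | 7.2 | 42 |
| east run | 12 | 48 |
| east run | 21 | 76 |
| north-east run | 0.84 | 3 |
| north-east run | 1.4 | 8 |
| north-east run | 2.5 | 24 |
| north-east run | 4.2 | 40 |
| north-east run | 7.2 | 77 |
| north-east run | 12 | 113 |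
| north-east run | 21 | 160 |
| south-east run | 0.84 | 112 |
| south-east run | 1.4 | 116 |
| south-east run | 2.5 | 116 |
| south-east run | 4.2 | 122 |
| south-east run | 7.2 | 119 |
| south-east run | 12 | 121 |
| south-east run | 21 | 113 |

(standard deviation of a reading: 4 mM)

- Overall: X -> Q.
- Constant volume, constant temperature.
- Readings of a species count what is bound in complexes too.
- An order is taken over about fifteen percent of the charge, up and down.

- reaction order in [X] at the outset, round the charge of the east run, defined at two percent of the X turned into Q (one fixed amount of Q, the same in the runs compared)
- Q in the west run at 63 min, as a share of the X charged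

Why is the south-east run flat? Either X and Q stand at equilibrium, or Q is made and lost at equal rates, a steady state in the usual term.

Which is it? Test the east run. At its last reading, Q over charge minus Q is 0.437, close to the 0.480 of the south-east start. Yet between its last two readings Q climbs at 3.11 mM min⁻¹, against 4.00 mM min⁻¹ on average up to 12 min.

Is that climb mere scatter? No: scatter gives that slope about 0.629 mM min⁻¹, well below the climb. I take the balance.

What does the balance give? The keeping constant, the share of Q lost per minute, is making rate over the level held: 4.00 mM min⁻¹ over 120 mM gives 0.0333 min⁻¹. The east rate serves because both flasks hold the same charge of X, 250 mM.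

And the west run? On my reckoning X is used at 0.0160 min⁻¹, so 36.5 % of it is left at 63 min, and a share of Q made at the start would keep 12.3 % over the same time. Consecutive first-order steps then give my figure: 22.4 % of the charge.

Its weak spot? At 48 mM of Q, my keeping constant puts the loss in the east run at 1.60 mM min⁻¹, so the rate I read is low and my share is, if anything, high. For the order I offer no figure.

The forecast says 0.8 and 33 %, holding that “adding Q stops net reaction at Q/X ≈ 0.48”.

The flask gives an order of 0.47, with rates of 5.6 mM min⁻¹ in the east run and 8.9 mM min⁻¹ in the north-east run at the fixed amount of Q, a ratio of 1.6. The west run gives 14.9 %, so my figure stands 7.5 percentage points above it and the forecast 18 points above it.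

    X ⇌ E (0.1116 min⁻¹, 0.1758 min⁻¹)
    E → Q (0.8280 min⁻¹)
    Q → Ju (0.05628 min⁻¹)
    2 X ⇌ X2, settled at all times (10.90 M⁻¹)

In the west run X went through E to Q while Q went on to Ju, and at 63 min Q stood at 37.2 mM. My keeping constant of 0.0333 min⁻¹ stands below the k4 of 0.0563 min⁻¹; with k4, that west Q was going to Ju at 2.09 mM min⁻¹, and the 160 mM of the last north-east reading gives about 9.01 mM min⁻¹.

All runs come from a simulation on assumed constants; scatter was added.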